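**Strategy.** Ring A is numbered from the butanoyl-bearing carbon 1 via carbon 2 (C–OH), carbon 3 (C–CH3), carbon 4 (C–OMe) and bridge-bearing carbon 5 to carbon 6 (C–OH). The key step exploits the strict alternation of oxygen and carbon substituents around this ring, with only the oxygen on carbon 4 etherified: a Diels–Alder/aromatisation between 1,3-dimethoxy-2-methyl-1-(trimethylsilyloxy)penta-1,3-diene (ring carbons 3 to 6) and 1-(propan-2-yloxy)hex-1-yn-3-one (ring carbons 2 and 1) forms the bonds between carbons 2 and 3 and between carbons 1 and 6 and delivers the hexasubstituted arene in one operation. Dealkylation then gives a symmetric resorcinol whose quinone methide is trapped by acetylfilicinic acid to form the methylene bridge.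

Key step: step 6

Remarks on the chemistry (assumptions):
- The alkyl group on the ynone oxygen is a spectator and is taken as isopropyl. In the cycloaddition product the hydroxyl on ring A carbon 6 already holds the butanoyl carbonyl in a chelate, so a primary ether on carbon 2 could not be removed by chelate-directed BCl3 cleavage and would compete with the twisted methyl ether on carbon 4. An isopropyl aryl ether is cleaved by BCl3 without a chelate.
- The ether is removed before the bridge is made. In the resulting diol the two ring methyl groups are equivalent, so the oxidation cannot give regioisomers, and the methylene-bridged product never meets a Lewis acid.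

Step 1
Reactants: 1 methyl 2-methyl-3-oxopentanoate
Product: 2 methyl 3-methoxy-2-methylpent-2-enoate (E/Z mixture)
Conditions: HC(OMe)3, H2SO4 (cat.), MeOH, rt; then distil
Reagents that add atoms: trimethyl orthoformate, COC(OC)OC
Why: Acid-catalysed ketalisation with the orthoformate and loss of methanol on distillation (enol ether formation from a β-keto ester) should give the β-methoxy enoate, and any deconjugated regioisomer is harmless because it leads to the same dienolate in step 2.

Step 2
Reactants: 2 methyl 3-methoxy-2-methylpent-2-enoate
Product: 3 1,3-dimethoxy-2-methyl-1-(trimethylsilyloxy)penta-1,3-diene (mixture of geometric isomers)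
Conditions: LiN(iPr)2, THF, −78 °C; Me3SiCl, −78 °C to rt; distil
Reagents that add atoms: chlorotrimethylsilane, C[Si](C)(C)Cl
Why: LiN(iPr)2 removes a γ-proton (from the CH2 of the ethyl group) of the vinylogous ester and the extended enolate is silylated on oxygen, the standard kinetic O-silylation route to 1-alkoxy-1-silyloxy-3-alkoxy dienes, with a double-bond geometry that is not controlled and does not matter.

Step 3
Reactants: 4 propan-2-ol; 5 trichloroethylene
Product: 7 (E)-1,2-dichloro-1-(propan-2-yloxy)ethene, via dichloroacetylene 6 (not isolated)
Conditions: KH, THF, 0 °C; Cl2C=CHCl, −50 °C to rt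
Reagents that add atoms: none
Why: KOiPr, formed from 4 and KH, dehydrochlorinates trichloroethylene to dichloroacetylene in solution and adds to it in anti fashion, which should give the (E)-dichloroenol ether (first stage of the dichlorovinyl ether route to ynol ethers).

Step 4
Reactants: 7 (E)-1,2-dichloro-1-(propan-2-yloxy)ethene; 8 butanal
Product: 10 1-(propan-2-yloxy)hex-1-yn-3-ol (racemic), via lithium 2-(propan-2-yloxy)ethynide 9 (not isolated)
Conditions: n-BuLi (2.2 equiv), THF, −78 to −40 °C; then 8, −78 °C; H2O, 0 °C
Reagents that add atoms: none
Why: Two equivalents of n-BuLi effect elimination of HCl and chlorine–lithium exchange to the lithium alkoxyacetylide, which adds 1,2 to butanal (acetylide addition to an aldehyde), the racemic carbinol centre being removed in step 5.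

Step 5
Reactants: 10 1-(propan-2-yloxy)hex-1-yn-3-ol
Product: 11 1-(propan-2-yloxy)hex-1-yn-3-one
Conditions: MnO2 (activated, excess), CH2Cl2, rt
Reagents that add atoms: none
Why: Activated MnO2 oxidises propargylic alcohols under neutral conditions, which avoids the acid-triggered Meyer–Schuster rearrangement of the alkoxyalkynyl carbinol.

Step 6
Reactants: 3 1,3-dimethoxy-2-methyl-1-(trimethylsilyloxy)penta-1,3-diene; 11 1-(propan-2-yloxy)hex-1-yn-3-one
Product: 13 1-[2-hydroxy-4-methoxy-3,5-dimethyl-6-(propan-2-yloxy)phenyl]butan-1-one, via cyclohexadiene cycloadduct 12 (not isolated)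
Conditions: 3 (2 equiv), PhMe (concentrated), rt to 45 °C; then 1 M HCl, THF, rt
Reagents that add atoms: none
Why: The γ-carbon of vinylogous silyl ketene acetal 3 (its methyl-bearing terminus, the future ring A carbon 3) bonds to the alkoxy-bearing β-carbon of ynone 11 (ring A carbon 2) and the ynone α-carbon (ring A carbon 1) bonds to the ketene acetal carbon (ring A carbon 6), either as a concerted, strongly asynchronous [4+2] cycloaddition or, in the stepwise limit, as a Mukaiyama–Michael addition followed by 6-(enolexo)-exo-trig closure of the allenolate carbon on the oxocarbenium carbon, so that ring A is closed as cyclohexa-1,4-diene 12. The closest known reaction type is the Diels–Alder/aromatisation of 1-alkoxy-1-silyloxy-3-alkoxy dienes with acetylenic ketones, applied here to an ynone whose β-carbon carries an alkoxy donor; this lowers its reactivity and is the reason for the excess of diene and the concentrated solution, while the temperature is held at or below 45 °C to stay under the onset of retro-ene loss of propene from the ynol ether. On acidic work-up the silyl group is lost, the hemiketal at ring A carbon 6 expels methanol and the resulting cross-conjugated dienone tautomerises through the hydrogen on ring A carbon 3, so the oxygen that carried silicon should survive as the hydroxyl hydrogen-bonded to the butanoyl carbonyl. The two sp3 centres of 12 are transient and disappear on aromatisation, so neither diene geometry nor facial selectivity matters and no stereocentre remains. The one selectivity required is regiochemical and is secured by matched polarity: the most nucleophilic diene terminus pairs with the most electrophilic alkyne carbon (β to the ketone and stabilised as an oxocarbenium ion by its own oxygen), which places the butanoyl group between two oxygens, the methoxy group para to it and the isopropoxy group on ring A carbon 2.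

Step 7
Reactants: 13 1-[2-hydroxy-4-methoxy-3,5-dimethyl-6-(propan-2-yloxy)phenyl]butan-1-one
Product: 14 1-(2,6-dihydroxy-4-methoxy-3,5-dimethylphenyl)butan-1-one
Conditions: BCl3 (3 equiv), CH2Cl2, −78 to 0 °C; then MeOH, H2O
Reagents that add atoms: none
Why: BCl3 cleaves secondary alkyl aryl ethers through an ionising pathway at or below 0 °C without needing a chelate, while the methyl ether on ring A carbon 4 is inert under these conditions and the hydroxyl on ring A carbon 6 is masked as its aryl–O–BCl2 chelate (selective Lewis-acid dealkylation of an isopropyl aryl ether).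

Step 8
Reactants: 15 2',4',6'-trihydroxyacetophenone
Product: 16 2-acetyl-3,5-dihydroxy-4,4-dimethylcyclohexa-2,5-dien-1-one (acetylfilicinic acid)
Conditions: NaOMe (3 equiv), MeI (2.2 equiv), MeOH, 0 °C to rt; then 1 M HCl
Reagents that add atoms: iodomethane, CI
Why: C-methylation of the phloroglucinol polyanion twice at one ring carbon with about two equivalents of MeI is the established dearomatising gem-dimethylation of acylphloroglucinols to acylfilicinic acids and leaves the other ring CH free as the nucleophilic carbon for step 9.

Step 9
Reactants: 14 1-(2,6-dihydroxy-4-methoxy-3,5-dimethylphenyl)butan-1-one; 16 acetylfilicinic acid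
Product: 18 2-acetyl-6-[(3-butanoyl-2,4-dihydroxy-6-methoxy-5-methylphenyl)methyl]-3,5-dihydroxy-4,4-dimethylcyclohexa-2,5-dien-1-one (target CNP0414731.0), via quinone methide 17 (not isolated)
Conditions: Ag2O (1.1 equiv), 16 (1.5 equiv), CH2Cl2–THF, rt, dark; then 1 M HCl wash
Reagents that add atoms: none
Why: Ag2O should oxidise the electron-rich phenol by two electrons with loss of a benzylic proton to quinone methide 17 (either methyl of the symmetric diol gives the same species, each being ortho to one hydroxyl and para to the other), and the free enol carbon of 16 adds to the exocyclic methylene in a Michael sense with rearomatisation (oxidative quinone methide generation and conjugate addition), forming the methylene bridge without any stereocentre.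

Compound list
1 | methyl 2-methyl-3-oxopentanoate (racemic) | CCC(=O)C(C)C(=O)OC | starting material
2 | methyl 3-methoxy-2-methylpent-2-enoate (E/Z mixture, geometry irrelevant) | CCC(OC)=C(C)C(=O)OC | intermediate
3 | 1,3-dimethoxy-2-methyl-1-(trimethylsilyloxy)penta-1,3-diene (mixture of geometric isomers, geometry irrelevant) | COC(O[Si](C)(C)C)=C(C)C(OC)=CC | intermediate
4 | propan-2-ol | CC(C)O | starting material
5 | trichloroethylene | ClC=C(Cl)Cl | starting material
6 | dichloroacetylene (not isolated) | ClC#CCl | intermediate
7 | (E)-1,2-dichloro-1-(propan-2-yloxy)ethene | CC(C)O/C(Cl)=C\Cl | intermediate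
8 | butanal | CCCC=O | starting material
9 | lithium 2-(propan-2-yloxy)ethynide (not isolated) | [Li]C#COC(C)C | intermediate
10 | 1-(propan-2-yloxy)hex-1-yn-3-ol (racemic) | CCCC(O)C#COC(C)C | intermediate
11 | 1-(propan-2-yloxy)hex-1-yn-3-one | CCCC(=O)C#COC(C)C | intermediate
12 | 1-[4,6-dimethoxy-3,5-dimethyl-2-(propan-2-yloxy)-6-(trimethylsilyloxy)cyclohexa-1,4-dien-1-yl]butan-1-one (diastereomer mixture, racemic, not isolated) | CCCC(=O)C1=C(OC(C)C)C(C)C(OC)=C(C)C1(OC)O[Si](C)(C)C | intermediate
13 | 1-[2-hydroxy-4-methoxy-3,5-dimethyl-6-(propan-2-yloxy)phenyl]butan-1-one | CCCC(=O)c1c(O)c(C)c(OC)c(C)c1OC(C)C | intermediate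
14 | 1-(2,6-dihydroxy-4-methoxy-3,5-dimethylphenyl)butan-1-one | CCCC(=O)c1c(O)c(C)c(OC)c(C)c1O | intermediate
15 | 2',4',6'-trihydroxyacetophenone | CC(=O)c1c(O)cc(O)cc1O | starting material
16 | 2-acetyl-3,5-dihydroxy-4,4-dimethylcyclohexa-2,5-dien-1-one (acetylfilicinic acid) | CC(=O)C1=C(O)C(C)(C)C(O)=CC1=O | intermediate
17 | 2-butanoyl-3-hydroxy-5-methoxy-4-methyl-6-methylidenecyclohexa-2,4-dien-1-one (not isolated) | CCCC(=O)C1=C(O)C(C)=C(OC)C(=C)C1=O | intermediate
18 | 2-acetyl-6-[(3-butanoyl-2,4-dihydroxy-6-methoxy-5-methylphenyl)methyl]-3,5-dihydroxy-4,4-dimethylcyclohexa-2,5-dien-1-one (achiral) | CCCC(=O)c1c(O)c(C)c(OC)c(CC2=C(O)C(C)(C)C(O)=C(C(C)=O)C2=O)c1O | target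

Step count. Total: 9 steps. Longest linear sequence: 6 steps (steps 3, 4, 5, 6, 7 and 9).

Steps most likely to fail

1. Step 6. The donor oxygen on the alkyne lowers its dienophilicity, so cycloaddition may lose out to hydrolysis or self-condensation of the diene, to retro-ene loss of propene from the ynol ether on warming, or to reaction at the ketene acetal double bond alone. The fallback sets out from 3 and comes back at 14; it joins the same four diene carbons to the remaining two ring carbons by ionic acylation and condensation chemistry. Diene 3 is acylated at its γ-carbon with acetyl chloride (CH2Cl2, −78 °C to rt) to give methyl 3-methoxy-2,4-dimethyl-5-oxohex-2-enoate F1. Its dianion (LiN(iPr)2, 2.2 equiv, THF, −78 °C) is acylated at the terminal methyl carbon with N-methoxy-N-methylbutanamide to give methyl 3-methoxy-2,4-dimethyl-5,7-dioxodec-2-enoate F2. NaOMe in MeOH then closes ring A by intramolecular Claisen condensation of the diketone methylene onto the ester, with loss of methanol and enolisation. This gives diol 14 directly, so step 7 is not needed.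

2. Step 9. Oxidation may run past the first quinone methide, since the product still carries a methyl ortho and para to hydroxyls. Ag2O may also deprotonate the acidic triketone 16 and oxidise its enolate to dimers, or the quinone methide may dimerise before it is trapped. The fallback sets out from 14 and comes back at 18; it activates the benzylic carbon by radical halogenation, not by phenol oxidation. Acetylation (Ac2O, pyridine, DMAP) gives 2-butanoyl-5-methoxy-4,6-dimethyl-1,3-phenylene diacetate F3. Wohl–Ziegler bromination (NBS, 1 equiv, AIBN, PhCF3, 80 °C) on the fully substituted ring gives 4-(bromomethyl)-2-butanoyl-5-methoxy-6-methyl-1,3-phenylene diacetate F4, a single monobromide because the two methyl groups are equivalent. C-alkylation of 16 with this bromide (Cs2CO3, MeCN, rt) gives 4-[(3-acetyl-2,4-dihydroxy-5,5-dimethyl-6-oxocyclohexa-1,3-dien-1-yl)methyl]-2-butanoyl-5-methoxy-6-methyl-1,3-phenylene diacetate F5. K2CO3 in MeOH at 0 °C removes both acetates and returns 18.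

3. Step 5 (with the isolation of 10 in step 4). Carbinol 10 may undergo acid-triggered Meyer–Schuster rearrangement to an α,β-unsaturated ester on the oxidant surface or during isolation, and oxidation may stall on deactivated MnO2. The fallback sets out from 7 and comes back at 11; it replaces addition plus oxidation by direct acylation. Acetylide 9 is generated from 7 as in step 4 and treated with N-methoxy-N-methylbutanamide (THF, −78 to 0 °C, inverse quench into cold aqueous NaH2PO4). The chelated tetrahedral adduct should collapse to ynone 11 only on work-up. This fallback makes no new compound (F0).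

Further compounds
F1 | step 6 | methyl 3-methoxy-2,4-dimethyl-5-oxohex-2-enoate (racemic, E/Z mixture) | COC(=O)C(C)=C(OC)C(C)C(C)=O
F2 | step 6 | methyl 3-methoxy-2,4-dimethyl-5,7-dioxodec-2-enoate (racemic, E/Z mixture) | COC(=O)C(C)=C(OC)C(C)C(=O)CC(=O)CCC
F3 | step 9 | 2-butanoyl-5-methoxy-4,6-dimethyl-1,3-phenylene diacetate | CCCC(=O)c1c(OC(C)=O)c(C)c(OC)c(C)c1OC(C)=O
F4 | step 9 | 4-(bromomethyl)-2-butanoyl-5-methoxy-6-methyl-1,3-phenylene diacetate | CCCC(=O)c1c(OC(C)=O)c(C)c(OC)c(CBr)c1OC(C)=O
F5 | step 9 | 4-[(3-acetyl-2,4-dihydroxy-5,5-dimethyl-6-oxocyclohexa-1,3-dien-1-yl)methyl]-2-butanoyl-5-methoxy-6-methyl-1,3-phenylene diacetate | CCCC(=O)c1c(OC(C)=O)c(C)c(OC)c(CC2=C(O)C(C)(C)C(O)=C(C(C)=O)C2=O)c1OC(C)=O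
F0 | step 5 | none | none
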